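**Assumption:** the SMILES is read as 15-acetoxylabda-7,13E-dien-17-oic acid of the normal labdane series (5S,9R,10S; 10-CH3 β, 5-H and 9-H α). This is the C-5/C-9/C-10 configuration of (+)-sclareolide. Labdane numbering is used throughout (C-17 is the carbon on C-8; C-11 and C-12 are the first two side-chain carbons on C-9).

## Retrosynthetic overview

1. Target 9 ⇐ Pinnick oxidation of enal 8; the C-17 aldehyde is carried as the latent acid so that only one carboxyl (C-12) is ever present for activation.
2. 8 ⇐ one light-driven three-component union forming C-11–C-12 and C-15–O: C-11 radical (from redox-active ester 6, loss of CO2) + isoprene + acetate, giving the 13E side chain.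
3. 6 ⇐ (+)-sclareolide 1 by lactone opening/dehydration to the Δ7 ester 2, allylic oxidation of C-17, saponification and activation.
4. No ring is formed: rings A and B (trans-decalin) and C-5, C-9, C-10 come intact from sclareolide.

## Route

Step 1
Reactants: 1 (+)-sclareolide
Product: 2 methyl 13,14,15,16-tetranorlabd-7-en-12-oate
Conditions: conc. H2SO4 (1 equiv), MeOH, reflux, 16 h; chromatography on AgNO3-impregnated SiO2
Reagents that add atoms: methanol, CO
Why: Acid-catalysed alkyl–oxygen ionisation of the tertiary lactone, E1 loss of the axial 7α-H (Zaitsev, endocyclic trisubstituted alkene) and Fischer esterification occur in one pot; C-5, C-9 and C-10 are untouched, the C-8 centre is deliberately destroyed, and the minor Δ8(17) and Δ8 isomers are removed on the silver-nitrate silica.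

Step 2
Reactants: 2 methyl 13,14,15,16-tetranorlabd-7-en-12-oate
Product: 4 methyl 17-oxo-13,14,15,16-tetranorlabd-7-en-12-oate, via allylic alcohol 3 (not isolated)
Conditions: SeO2 (1.5 equiv), 1,4-dioxane (1% H2O), 100 °C, 3 h
Reagents that add atoms: selenium dioxide, O=[Se]=O
Why: Riley allylic oxidation (ene reaction of SeO2, then [2,3]-sigmatropic shift) attacks the methyl on the more substituted alkene carbon in preference to the hindered tertiary 9-H (order CH2 > CH3 > CH, as in the drimenyl acetate series), and the primary allylic alcohol 3 is oxidised on to the conjugated aldehyde; no stereocentre is touched.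

Step 3
Reactants: 4 methyl 17-oxo-13,14,15,16-tetranorlabd-7-en-12-oate
Product: 5 17-oxo-13,14,15,16-tetranorlabd-7-en-12-oic acid
Conditions: LiOH·H2O (3 equiv), THF/H2O 3:1, 0 °C to rt; then 1 M HCl to pH 3
Reagents that add atoms: lithium hydroxide, [Li+].[OH-]
Why: Ordinary saponification of an unhindered CH2CO2Me ester; the enal has no α-hydrogen, C-9 is not activated by either carbonyl and so is not epimerised.

Step 4
Reactants: 5 17-oxo-13,14,15,16-tetranorlabd-7-en-12-oic acid
Product: 6 1,3-dioxoisoindolin-2-yl 17-oxo-13,14,15,16-tetranorlabd-7-en-12-oate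
Conditions: N-hydroxyphthalimide (1.1 equiv), DIC (1.1 equiv), DMAP (5 mol%), CH2Cl2, 0 °C to rt
Reagents that add atoms: N-hydroxyphthalimide, ON1C(=O)c2ccccc2C1=O
Why: Carbodiimide (Steglich-type) esterification gives the crystalline redox-active ester; the conjugated aldehyde and the stereocentres are inert under these neutral conditions.

Step 5
Reactants: 6 1,3-dioxoisoindolin-2-yl 17-oxo-13,14,15,16-tetranorlabd-7-en-12-oate; 7 isoprene (10 equiv)
Product: 8 17-oxolabda-7,13E-dien-15-yl acetate
Conditions: Pd(PPh3)4 (5 mol%), Bu4NOAc (3 equiv), AcOH (2 equiv), degassed DMA (0.1 M), 450 nm LEDs, 20 °C, sealed tube, stopped at full conversion of 6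
Reagents that add atoms: tetrabutylammonium acetate, CCCC[N+](CCCC)(CCCC)CCCC.CC(=O)[O-]; acetic acid, CC(=O)O (one acetate pool, acetic acid being the net source)
Why: Proposed new method: a visible-light, Pd(PPh3)4-catalysed decarboxylative 1,4-alkyl-acetoxylation of isoprene, in which photoexcited zerovalent palladium reduces the N-acyloxyphthalimide by single-electron transfer, the C-11 primary radical (after loss of CO2) adds to the methyl-bearing CH2 terminus of s-trans isoprene to give the more substituted, E-configured allyl radical, this recombines with monovalent palladium to the π-allyl complex of divalent palladium, and acetate attacks the unhindered CH2 terminus to give the linear 13E allylic acetate (C-11–C-12 and C-15–O bonds formed, alkene geometry inherited from the diene conformer, AcOH keeping the phthalimide by-product protonated so that it does not compete as nucleophile); the closest known reaction type is the photoinduced palladium-catalysed three-component 1,4-aminoalkylation of 1,3-dienes with redox-active esters or alkyl halides and N-nucleophiles, which has not been shown with acetate as the terminating nucleophile, and no decalin stereocentre is involved.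

Step 6
Reactants: 8 17-oxolabda-7,13E-dien-15-yl acetate
Product: 9 15-acetoxylabda-7,13E-dien-17-oic acid (target)
Conditions: NaClO2 (3 equiv), NaH2PO4 (3 equiv), 2-methyl-2-butene (20 equiv), t-BuOH/H2O 4:1, 0 °C to rt
Reagents that add atoms: sodium chlorite, [Na+].[O-]Cl=O
Why: Pinnick (Lindgren–Kraus) oxidation converts the conjugated aldehyde to the acid under buffered conditions that leave the allylic acetate, both trisubstituted alkenes (HOCl scavenged by 2-methyl-2-butene) and all stereocentres untouched.

## Compound list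

1 | (+)-sclareolide, (3aR,5aS,9aS,9bR)-3a,6,6,9a-tetramethyldecahydronaphtho[2,1-b]furan-2(1H)-one | O=C1C[C@H]2[C@](C)(O1)CC[C@H]3C(C)(C)CCC[C@]23C | starting material
2 | methyl 13,14,15,16-tetranorlabd-7-en-12-oate, methyl 2-[(1S,4aS,8aS)-2,5,5,8a-tetramethyl-1,4,4a,5,6,7,8,8a-octahydronaphthalen-1-yl]acetate | COC(=O)C[C@H]1C(C)=CC[C@H]2C(C)(C)CCC[C@]12C | intermediate
3 | methyl 17-hydroxy-13,14,15,16-tetranorlabd-7-en-12-oate, methyl 2-[(1R,4aS,8aS)-2-(hydroxymethyl)-5,5,8a-trimethyl-1,4,4a,5,6,7,8,8a-octahydronaphthalen-1-yl]acetate | COC(=O)C[C@H]1C(CO)=CC[C@H]2C(C)(C)CCC[C@]12C | intermediate (not isolated)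
4 | methyl 17-oxo-13,14,15,16-tetranorlabd-7-en-12-oate, methyl 2-[(1R,4aS,8aS)-2-formyl-5,5,8a-trimethyl-1,4,4a,5,6,7,8,8a-octahydronaphthalen-1-yl]acetate | COC(=O)C[C@H]1C(C=O)=CC[C@H]2C(C)(C)CCC[C@]12C | intermediate
5 | 17-oxo-13,14,15,16-tetranorlabd-7-en-12-oic acid, 2-[(1R,4aS,8aS)-2-formyl-5,5,8a-trimethyl-1,4,4a,5,6,7,8,8a-octahydronaphthalen-1-yl]acetic acid | OC(=O)C[C@H]1C(C=O)=CC[C@H]2C(C)(C)CCC[C@]12C | intermediate
6 | 1,3-dioxoisoindolin-2-yl 17-oxo-13,14,15,16-tetranorlabd-7-en-12-oate (N-acyloxyphthalimide of 5; 1R,4aS,8aS) | O=C(C[C@H]1C(C=O)=CC[C@H]2C(C)(C)CCC[C@]12C)ON1C(=O)c2ccccc2C1=O | intermediate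
7 | isoprene (2-methylbuta-1,3-diene) | C=CC(C)=C | starting material
8 | 17-oxolabda-7,13E-dien-15-yl acetate, (2E)-5-[(1R,4aS,8aS)-2-formyl-5,5,8a-trimethyl-1,4,4a,5,6,7,8,8a-octahydronaphthalen-1-yl]-3-methylpent-2-en-1-yl acetate | CC(=O)OC/C=C(\C)CC[C@H]1C(C=O)=CC[C@H]2C(C)(C)CCC[C@]12C | intermediate
9 | 15-acetoxylabda-7,13E-dien-17-oic acid, (1R,4aS,8aS)-1-[(3E)-5-acetoxy-3-methylpent-3-en-1-yl]-5,5,8a-trimethyl-1,4,4a,5,6,7,8,8a-octahydronaphthalene-2-carboxylic acid | CC(=O)OC/C=C(\C)CC[C@H]1C(C(=O)O)=CC[C@H]2C(C)(C)CCC[C@]12C | target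

## Step count and risks

Total steps: 6. Longest linear sequence: 6 (1 → 2 → 4 → 5 → 6 → 8 → 9).

**Step 5 (the proposed new reaction) is the most likely to fail.** The foreseeable problems are:
- radical attack at the other diene terminus, giving the 14-methyl regioisomer;
- N-allylation by phthalimide;
- β-hydride loss from the allyl-palladium species to give a triene;
- erosion of the 13E geometry if zerovalent palladium re-ionises the product;
- 1,2-vinyl shift of the homoallylic C-11 radical (slow relative to trapping by neat-excess isoprene).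

The fallback uses known chemistry only; it sets out from 2 and comes back at 8. LiAlH4 in THF reduces 2 to 13,14,15,16-tetranorlabd-7-en-12-ol F7. I2, PPh3 and imidazole give 12-iodo-13,14,15,16-tetranorlabd-7-ene F8. LiC≡CH·H2NCH2CH2NH2 in DMSO gives the terminal alkyne 15,16-dinorlabd-7-en-13-yne F9. Zirconium-catalysed carboalumination (Me3Al, Cp2ZrCl2, CH2Cl2; then n-BuLi and (CH2O)n) adds methyl and CH2OH syn across the alkyne and gives labda-7,13E-dien-15-ol F10 with the E geometry fixed by the syn addition. Ac2O and pyridine give labda-7,13E-dien-15-yl acetate F11. SeO2 with t-BuOOH in CH2Cl2, finished with MnO2, oxidises C-17 through 17-hydroxylabda-7,13E-dien-15-yl acetate F12 to 8. The side-chain alkene is expected to survive because its allylic acetate deactivates it, as in geranyl acetate where SeO2 attacks only the remote alkene. Step 6 then follows unchanged.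

**Step 1 is the second risk.** The E1 elimination may give too much of the Δ8(17) or Δ8 isomers, and prolonged acid could epimerise C-9 through the Δ8 alkene. The fallback sets out from 1 and comes back at 3, bypassing 2. KOH in MeOH, then MeI in DMF on the potassium salt, gives methyl 8α-hydroxy-13,14,15,16-tetranorlabdan-12-oate F1. SOCl2 and pyridine in CH2Cl2 at −78 °C give the exocyclic alkene methyl 13,14,15,16-tetranorlabd-8(17)-en-12-oate F2 by anti elimination; the equatorial 8α-oxygen has anti-periplanar hydrogens only on the methyl group. mCPBA from the open α-face gives methyl 8α,17-epoxy-13,14,15,16-tetranorlabdan-12-oate F3. Et2Al(TMP) (diethylaluminium 2,2,6,6-tetramethylpiperidide) in benzene at 0 °C isomerises the epoxide to the allylic alcohol 3, removing a secondary C-7 hydrogen in preference to the tertiary 9-H. Compound 3 is isolated here and oxidised with MnO2 in CH2Cl2 to 4.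

**Step 2 is the third risk.** The intermediate alcohol 3 may lactonise onto the C-12 ester before it is oxidised, or the ring CH2 at C-6 may be attacked. The fallback avoids selenium; it sets out from 2 and comes back at 4. mCPBA gives methyl 7α,8α-epoxy-13,14,15,16-tetranorlabdan-12-oate F4. Et2Al(TMP) opens it by removing a C-17 methyl hydrogen to give methyl 7α-hydroxy-13,14,15,16-tetranorlabd-8(17)-en-12-oate F5. SOCl2 in Et2O transposes this by SNi′ substitution to the primary allylic chloride methyl 17-chloro-13,14,15,16-tetranorlabd-7-en-12-oate F6. 4-Methylmorpholine N-oxide in MeCN (Ganem-type oxidation of an allylic halide) gives 4.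

Further compounds
F1 | step 1 | methyl 8α-hydroxy-13,14,15,16-tetranorlabdan-12-oate | COC(=O)C[C@H]1[C@](C)(O)CC[C@H]2C(C)(C)CCC[C@]12C
F2 | step 1 | methyl 13,14,15,16-tetranorlabd-8(17)-en-12-oate | COC(=O)C[C@H]1C(=C)CC[C@H]2C(C)(C)CCC[C@]12C
F3 | step 1 | methyl 8α,17-epoxy-13,14,15,16-tetranorlabdan-12-oate | COC(=O)C[C@H]1[C@@]3(CO3)CC[C@H]2C(C)(C)CCC[C@]12C
F4 | step 2 | methyl 7α,8α-epoxy-13,14,15,16-tetranorlabdan-12-oate | COC(=O)C[C@H]1[C@]3(C)O[C@@H]3C[C@H]2C(C)(C)CCC[C@]12C
F5 | step 2 | methyl 7α-hydroxy-13,14,15,16-tetranorlabd-8(17)-en-12-oate | COC(=O)C[C@H]1C(=C)[C@H](O)C[C@H]2C(C)(C)CCC[C@]12C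
F6 | step 2 | methyl 17-chloro-13,14,15,16-tetranorlabd-7-en-12-oate | COC(=O)C[C@H]1C(CCl)=CC[C@H]2C(C)(C)CCC[C@]12C
F7 | step 5 | 13,14,15,16-tetranorlabd-7-en-12-ol | OCC[C@H]1C(C)=CC[C@H]2C(C)(C)CCC[C@]12C
F8 | step 5 | 12-iodo-13,14,15,16-tetranorlabd-7-ene | ICC[C@H]1C(C)=CC[C@H]2C(C)(C)CCC[C@]12C
F9 | step 5 | 15,16-dinorlabd-7-en-13-yne | C#CCC[C@H]1C(C)=CC[C@H]2C(C)(C)CCC[C@]12C
F10 | step 5 | labda-7,13E-dien-15-ol | OC/C=C(\C)CC[C@H]1C(C)=CC[C@H]2C(C)(C)CCC[C@]12C
F11 | step 5 | labda-7,13E-dien-15-yl acetate | CC(=O)OC/C=C(\C)CC[C@H]1C(C)=CC[C@H]2C(C)(C)CCC[C@]12C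
F12 | step 5 | 17-hydroxylabda-7,13E-dien-15-yl acetate | CC(=O)OC/C=C(\C)CC[C@H]1C(CO)=CC[C@H]2C(C)(C)CCC[C@]12C
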